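The eleven-membered carbocycle is cut between the E-vinyl CH of its 1,3-diene and the quaternary ring carbon C(CH3)2. That carbon is flanked by the carbinol carbon. At the ketone level it therefore becomes the α-carbon of a tetrasubstituted enolate, while the vinyl CH becomes an alkenyl iodide. The precursor is an open-chain α-chloro ketone that ends in an (E)-1-iodo-1,3-diene. In one operation zinc turns the C–Cl bond into a regiodefined enolate and palladium couples it with the iodide. The ring closes, the quaternary carbon forms and both E alkenes survive. A ketal Claisen rearrangement builds the precursor, and CBS reduction then sets the only stereocentre.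

Key step: step 7

Remark: read by the CIP rules, the single stereocentre of the target is R.

Step 1
Reactants: 1 3-chloro-3-methylbutan-2-one
Product: 2 2-chloro-3,3-dimethoxy-2-methylbutane
Conditions: HC(OMe)3, MeOH, p-TsOH (cat.), 40 °C
Reagents that add atoms: trimethyl orthoformate, COC(OC)OC
Why: Acid-catalysed ketalisation with the orthoformate as water scavenger converts the only carbonyl group into the dimethyl ketal, and the tertiary chloride beside it ionises too poorly to be displaced.

Step 2
Reactants: 3 2-methylbut-1-en-3-yne; 4 oxirane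
Product: 6 4-methylidenehex-5-yn-1-ol, via dipotassium enyne dianion 5 (not isolated)
Conditions: n-BuLi (2 equiv), KOt-Bu (2 equiv), THF/hexane, −78 to −20 °C; then oxirane (1 equiv), −78 °C to rt; H2O
Reagents that add atoms: none
Why: Superbase dimetalation removes the acetylenic proton and one allylic methyl proton, the far more reactive allyl terminus opens oxirane by SN2, and only one constitution can result because both CH2 ends of the allyl anion are equivalent.

Step 3
Reactants: 6 4-methylidenehex-5-yn-1-ol
Product: 8 (5E)-6-iodo-4-methylidenehex-5-en-1-ol, via doubly zirconated dienyl alkoxide 7 (not isolated)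
Conditions: Cp2Zr(H)Cl (2.2 equiv), THF, 0 °C to rt; then I2, −78 to 0 °C; H2O
Reagents that add atoms: iodine, II
Why: Hydrozirconation adds Zr–H syn across the terminal alkyne with zirconium on the terminal carbon (one equivalent is consumed by the hydroxyl group), and iodinolysis of the C–Zr bond with retention fixes the E-iodide.

Step 4
Reactants: 8 (5E)-6-iodo-4-methylidenehex-5-en-1-ol
Product: 9 (5E)-6-iodo-4-methylidenehex-5-enal
Conditions: TEMPO (cat.), PhI(OAc)2, CH2Cl2, rt
Reagents that add atoms: none
Why: The oxoammonium (TEMPO) oxidation of the primary alcohol stops at the aldehyde and leaves the iodo-diene untouched.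

Step 5
Reactants: 9 (5E)-6-iodo-4-methylidenehex-5-enal; 10 prop-1-en-2-ylmagnesium bromide
Product: 11 (7E)-8-iodo-2-methyl-6-methylideneocta-1,7-dien-3-ol (racemic)
Conditions: THF, −78 °C; H2O
Reagents that add atoms: none
Why: Grignard 1,2-addition to the aldehyde is much faster at low temperature than iodine–magnesium exchange, and the new carbinol centre forms as a racemate, which is harmless because step 6 erases it.

Step 6
Reactants: 11 (7E)-8-iodo-2-methyl-6-methylideneocta-1,7-dien-3-ol; 2 2-chloro-3,3-dimethoxy-2-methylbutane
Product: 13 (6E,11E)-2-chloro-12-iodo-2,6-dimethyl-10-methylidenedodeca-6,11-dien-3-one, via allyl vinyl ether 12 (not isolated)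
Conditions: 2 (3 equiv), 2,4-dinitrophenol (cat.), toluene, 110 °C, MeOH distilled off
Reagents that add atoms: none
Why: In this ketal Claisen rearrangement, alcohol exchange and loss of methanol can place the vinyl ether only on the CH3 side of 2 (the other side is quaternary), and the chair transition state with the side chain equatorial turns the carbinol centre into the E-trisubstituted alkene while delivering the α-chloro ketone.

Step 7
Reactants: 13 (6E,11E)-2-chloro-12-iodo-2,6-dimethyl-10-methylidenedodeca-6,11-dien-3-one
Product: 15 (3E,8E)-2,2,9-trimethyl-5-methylidenecycloundeca-3,8-dien-1-one, via chlorozinc enolate 14 (not isolated)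
Conditions: activated Zn dust, THF, 0 °C to rt; the decanted solution is added by syringe pump over 12 h to Pd2(dba)3 (10 mol %), P(t-Bu)3 (25 mol %), THF, 50 °C, final 1 mM
Reagents that add atoms: none
Why: Zinc inserts into the activated tertiary C–Cl bond and gives the tetrasubstituted enolate 14 with its double bond fixed towards the C(CH3)2 carbon; zerovalent palladium then adds oxidatively to the dienyl C–I bond, the zinc enolate transmetalates within the same molecule to a twelve-membered palladacycle, and reductive elimination joins the vinyl CH to the C(CH3)2 carbon. The closest known reaction types are the Negishi-type coupling of Reformatsky reagents with aryl and alkenyl halides and the intramolecular palladium-catalysed α-alkenylation of ketone enolates, including cases that build quaternary carbons. The eleven-membered carbocycle closes end to end, both reacting atoms becoming ring members, helped by three rigid sp2 units and the gem-dimethyl group that remove free rotors, and by pseudo-high dilution against oligomerisation. No stereocentre is formed; the E geometry of the new ring alkene is carried over from the iodide because oxidative addition and reductive elimination both run with retention. Regioselectivity is secured by the position of the chlorine and by the base-free medium, so the CH2 on the other side of the carbonyl never becomes nucleophilic. Chemoselectivity is secured because the E-alkenylpalladium cannot reach the trisubstituted alkene in a six- or seven-membered Heck closure (that would need a trans double bond in a small ring), a zinc enolate does not add to unactivated alkenes, and the bulky electron-rich phosphine favours reductive elimination over β-hydride loss from the methyl groups.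

Step 8
Reactants: 15 (3E,8E)-2,2,9-trimethyl-5-methylidenecycloundeca-3,8-dien-1-one
Product: 16 (1R,3E,8E)-2,2,9-trimethyl-5-methylidenecycloundeca-3,8-dien-1-ol
Conditions: (S)-2-methyl-CBS-oxazaborolidine (20 mol %), catecholborane, toluene, −78 to −40 °C; H2O
Reagents that add atoms: none
Why: In the Corey–Bakshi–Shibata reduction the (S)-oxazaborolidine binds the carbonyl oxygen anti to the bulkier quaternary flank and delivers hydride to the face that gives the R carbinol, as with tert-alkyl alkyl ketones, and catecholborane at low temperature should not hydroborate the alkenes.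

Step 9
Reactants: 16 (1R,3E,8E)-2,2,9-trimethyl-5-methylidenecycloundeca-3,8-dien-1-ol; 17 4-acetoxy-3-methoxybenzoic acid
Product: 18 (1R,3E,8E)-2,2,9-trimethyl-5-methylidenecycloundeca-3,8-dien-1-yl 4-acetoxy-3-methoxybenzoate
Conditions: DCC, DMAP, toluene, rt to 60 °C
Reagents that add atoms: none
Why: Steglich esterification through the acylpyridinium ion acylates the hindered alcohol at oxygen, so the C–O bond and the stereocentre stay untouched, while the phenol is masked as its acetate.

Step 10
Reactants: 18 (1R,3E,8E)-2,2,9-trimethyl-5-methylidenecycloundeca-3,8-dien-1-yl 4-acetoxy-3-methoxybenzoate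
Product: 19 (1R,3E,8E)-2,2,9-trimethyl-5-methylidenecycloundeca-3,8-dien-1-yl 4-hydroxy-3-methoxybenzoate (target)
Conditions: pyrrolidine (1.2 equiv), CH2Cl2, 0 °C to rt
Reagents that add atoms: none
Why: Aminolysis of the activated aryl acetate is far faster than attack on the hindered secondary benzoate, so only the phenol is unmasked.

Compound list
1 | 3-chloro-3-methylbutan-2-one | CC(=O)C(C)(C)Cl | starting material
2 | 2-chloro-3,3-dimethoxy-2-methylbutane | COC(C)(OC)C(C)(C)Cl | intermediate
3 | 2-methylbut-1-en-3-yne | C=C(C)C#C | starting material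
4 | oxirane | C1CO1 | starting material
5 | dipotassium salt of the enyne dianion | [CH2-]C(=C)C#[C-].[K+].[K+] | intermediate
6 | 4-methylidenehex-5-yn-1-ol | OCCCC(=C)C#C | intermediate
7 | doubly zirconated (E)-dienyl alkoxide | Cl[Zr](/C=C/C(=C)CCCO[Zr](Cl)(C1C=CC=C1)C1C=CC=C1)(C1C=CC=C1)C1C=CC=C1 | intermediate
8 | (5E)-6-iodo-4-methylidenehex-5-en-1-ol | OCCCC(=C)/C=C/I | intermediate
9 | (5E)-6-iodo-4-methylidenehex-5-enal | O=CCCC(=C)/C=C/I | intermediate
10 | prop-1-en-2-ylmagnesium bromide | C=C(C)[Mg]Br | starting material
11 | (7E)-8-iodo-2-methyl-6-methylideneocta-1,7-dien-3-ol, racemic | C=C(C)C(O)CCC(=C)/C=C/I | intermediate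
12 | allyl vinyl ether from 11 and 2 | C=C(OC(CCC(=C)/C=C/I)C(C)=C)C(C)(C)Cl | intermediate
13 | (6E,11E)-2-chloro-12-iodo-2,6-dimethyl-10-methylidenedodeca-6,11-dien-3-one | CC(C)(Cl)C(=O)CC/C(C)=C/CCC(=C)/C=C/I | intermediate
14 | chlorozinc enolate of the dechlorinated ketone | CC(C)=C(O[Zn]Cl)CC/C(C)=C/CCC(=C)/C=C/I | intermediate
15 | (3E,8E)-2,2,9-trimethyl-5-methylidenecycloundeca-3,8-dien-1-one | C=C1/C=C/C(C)(C)C(=O)CC/C(C)=C/CC1 | intermediate
16 | (1R,3E,8E)-2,2,9-trimethyl-5-methylidenecycloundeca-3,8-dien-1-ol | C=C1/C=C/C(C)(C)[C@H](O)CC/C(C)=C/CC1 | intermediate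
17 | 4-acetoxy-3-methoxybenzoic acid | CC(=O)Oc1ccc(C(=O)O)cc1OC | starting material
18 | (1R,3E,8E)-2,2,9-trimethyl-5-methylidenecycloundeca-3,8-dien-1-yl 4-acetoxy-3-methoxybenzoate | C=C1/C=C/C(C)(C)[C@H](OC(=O)c2ccc(OC(C)=O)c(OC)c2)CC/C(C)=C/CC1 | intermediate
19 | (1R,3E,8E)-2,2,9-trimethyl-5-methylidenecycloundeca-3,8-dien-1-yl 4-hydroxy-3-methoxybenzoate | C=C1/C=C/C(C)(C)[C@H](OC(=O)c2ccc(O)c(OC)c2)CC/C(C)=C/CC1 | target

Total step count: 10. Longest linear sequence: 9 (steps 2 to 10).

Steps most likely to fail

1. Step 7. Ring closure may lose against intermolecular coupling, and the hindered zinc enolate may be protonated or may transmetalate too slowly. The fallback forms the same bond by an aldol-type closure instead of a cross-coupling.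
 - It sets out from 6. TEMPO/PhI(OAc)2 oxidation gives 4-methylidenehex-5-ynal F1, and two equivalents of 10 give 2-methyl-6-methylideneoct-1-en-7-yn-3-ol F2.
 - The ketal Claisen rearrangement with 2 gives (6E)-2-chloro-2,6-dimethyl-10-methylidenedodec-6-en-11-yn-3-one F3.
 - Hydroboration of the terminal alkyne with Cy2BH and oxidation with NaBO3 give the β,γ-unsaturated aldehyde (6E)-11-chloro-7,11-dimethyl-3-methylidene-10-oxododec-6-enal F4.
 - SmI2 in dilute THF at −78 °C reduces the C–Cl bond to a samarium enolate, which adds to the aldehyde within a chelate. This intramolecular Reformatsky-type reaction is well documented for medium rings. It gives (8E)-3-hydroxy-2,2,9-trimethyl-5-methylidenecycloundec-8-en-1-one F5.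
 - Dehydration with the Burgess reagent can run only towards the CH2 next to the methylidene carbon, because the other neighbour is quaternary. The route is rejoined at 15.

2. Step 6. Acid and heat may ionise or dehydrate the allylic alcohol, and the chloro ketal may lose HCl or methanol before exchange takes place. The fallback separates chain extension from the definition of the enolate.
 - It sets out from 11. An orthoester Claisen rearrangement (MeC(OEt)3, cat. propionic acid, 140 °C) gives ethyl (4E,9E)-10-iodo-4-methyl-8-methylidenedeca-4,9-dienoate F6.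
 - AlMe3 and MeNH(OMe)·HCl give the Weinreb amide (4E,9E)-10-iodo-N-methoxy-N,4-dimethyl-8-methylidenedeca-4,9-dienamide F7.
 - Addition of 10 gives the isopropenyl ketone (6E,11E)-12-iodo-2,6-dimethyl-10-methylidenedodeca-1,6,11-trien-3-one F8.
 - Conjugate reduction with LiBH(s-Bu)3 at −78 °C, followed by ZnCl2 in the same flask, gives the same regiodefined zinc enolate. The route is rejoined at 14.

3. Step 8. Facial discrimination may be weak in the conformationally mobile ring, and uncatalysed background reduction may erode the enantiomeric purity. The fallback replaces asymmetric induction by a resolution.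
 - It sets out from 15. LiAlH4 gives racemic (3E,8E)-2,2,9-trimethyl-5-methylidenecycloundeca-3,8-dien-1-ol F9.
 - Esterification with (S)-2-methoxy-2-phenylacetic acid (DCC, DMAP) gives the (1R)-alcohol (S)-2-methoxy-2-phenylacetate F10 and the (1S)-alcohol (S)-2-methoxy-2-phenylacetate F11.
 - The two esters are separated by chromatography.
 - Reductive cleavage of the (1R) ester with i-Bu2AlH rejoins the route at 16.

Further compounds
F1 | step 7 | 4-methylidenehex-5-ynal | O=CCCC(=C)C#C
F2 | step 7 | 2-methyl-6-methylideneoct-1-en-7-yn-3-ol, racemic | C=C(C)C(O)CCC(=C)C#C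
F3 | step 7 | (6E)-2-chloro-2,6-dimethyl-10-methylidenedodec-6-en-11-yn-3-one | CC(C)(Cl)C(=O)CC/C(C)=C/CCC(=C)C#C
F4 | step 7 | (6E)-11-chloro-7,11-dimethyl-3-methylidene-10-oxododec-6-enal | O=CCC(=C)CC/C=C(\C)CCC(=O)C(C)(C)Cl
F5 | step 7 | (8E)-3-hydroxy-2,2,9-trimethyl-5-methylidenecycloundec-8-en-1-one, racemic | C=C1CC(O)C(C)(C)C(=O)CC/C(C)=C/CC1
F6 | step 6 | ethyl (4E,9E)-10-iodo-4-methyl-8-methylidenedeca-4,9-dienoate | CCOC(=O)CC/C(C)=C/CCC(=C)/C=C/I
F7 | step 6 | (4E,9E)-10-iodo-N-methoxy-N,4-dimethyl-8-methylidenedeca-4,9-dienamide | CON(C)C(=O)CC/C(C)=C/CCC(=C)/C=C/I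
F8 | step 6 | (6E,11E)-12-iodo-2,6-dimethyl-10-methylidenedodeca-1,6,11-trien-3-one | C=C(C)C(=O)CC/C(C)=C/CCC(=C)/C=C/I
F9 | step 8 | (3E,8E)-2,2,9-trimethyl-5-methylidenecycloundeca-3,8-dien-1-ol, racemic | C=C1/C=C/C(C)(C)C(O)CC/C(C)=C/CC1
F10 | step 8 | (1R,3E,8E)-2,2,9-trimethyl-5-methylidenecycloundeca-3,8-dien-1-yl (S)-2-methoxy-2-phenylacetate | C=C1/C=C/C(C)(C)[C@H](OC(=O)[C@@H](OC)c2ccccc2)CC/C(C)=C/CC1
F11 | step 8 | (1S,3E,8E)-2,2,9-trimethyl-5-methylidenecycloundeca-3,8-dien-1-yl (S)-2-methoxy-2-phenylacetate | C=C1/C=C/C(C)(C)[C@@H](OC(=O)[C@@H](OC)c2ccccc2)CC/C(C)=C/CC1
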